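## Retrosynthetic overview
1. Ring C is formed last. Retro-oxa-6π opening of the pyran gives an ortho-quinone methide, which is the dehydrogenated form of the symmetrical 3,5-diprenyl-2,3',4,6-tetrahydroxybenzophenone.
2. The two aryl–prenyl bonds come from double C-alkylation of 2,3',4,6-tetrahydroxybenzophenone with prenyl bromide.
3. Ring A is formed first. A retro-Claisen cut of the ring bond next to the aroyl-bearing carbon gives the linear tetraketide ArCO-CH2-CO-CH2-CO-CH2-CO2Me, the chain that benzophenone synthase folds.
4. The tetraketide is a 3-hydroxybenzoyl starter (methyl 3-hydroxybenzoate, ring B bought) plus a triketide (dianion of triacetic acid lactone). Ring order: B (bought), A, C.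

Assumption: the target SMILES holds no stereocentre and no stereogenic double bond, so the compound is achiral and needs no enantiocontrol. The only geometric descriptor in the route belongs to the transient compound 8.

## Route

Step 1
Reactants: 1 4-hydroxy-6-methyl-2H-pyran-2-one (triacetic acid lactone); 2 methyl 3-hydroxybenzoate
Product: 5 2,3',4,6-tetrahydroxybenzophenone, via phenacylpyrone 3 (not isolated), via triketo ester 4 (not isolated)
Conditions: 1 (1.2 equiv), LiN(iPr)2 (4.3 equiv), THF, −78 → 0 °C; 2, −78 °C → rt; MeOH quench, Mg(OMe)2 (6 equiv), MeOH, THF distilled off, reflux 16 h; 2 M HCl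
Reagents that add atoms: none
Why: Proposed new method: the dilithio derivative of 1 is acylated at its terminal CH2 by the ester of 2 (Claisen-type γ-acylation of a 1,3-dicarbonyl dianion, with extra base covering the phenol of 2 and the acidic CH2 of 3); methoxide, set free from 2 and supplied in excess as Mg(OMe)2, then opens the lactone of 3 to the chelated tetraketide 4, whose three ketones are masked as magnesium enolates so that the ester is the only electrophile left, and C6 attacks C1 (6-exo Claisen/Dieckmann cyclisation, the benzophenone synthase folding) with loss of methoxide and irreversible aromatisation to the phloroglucinolate; the closest known reaction types are acylation of the triacetic acid lactone dianion with aromatic esters, Mg(OMe)2-induced conversion of 6-(2-oxoalkyl)-4-hydroxy-2-pyrones into acylphloroglucinols, and base-induced cyclisation of 7-aryl-3,5,7-trioxoheptanoates; only the telescoping and the unprotected phenol are new, and no stereocentre is formed.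

Step 2
Reactants: 5 2,3',4,6-tetrahydroxybenzophenone; 6 prenyl bromide (1-bromo-3-methylbut-2-ene)
Product: 7 [2,4,6-trihydroxy-3,5-bis(3-methylbut-2-en-1-yl)phenyl](3-hydroxyphenyl)methanone
Conditions: 6 (2.1 equiv), KOH (2.1 equiv, in two portions), degassed H2O, 0 °C → rt, argon; 1 M HCl to pH 4 at 0 °C
Reagents that add atoms: prenyl bromide (6), CC(C)=CCBr, two equivalents
Why: The limiting base ionises ring A (pKa about 7 to 8) ahead of the ring B phenol (about 9.3), and in water, with its oxygens solvated, this acylphloroglucinolate attacks prenyl bromide through carbon (SN2 C-alkylation of a vinylogous enolate, mirroring the aromatic prenyltransferase steps) at each of the two equivalent free positions and rearomatises each time; no stereocentre is formed.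

Step 3
Reactants: 7 [2,4,6-trihydroxy-3,5-bis(3-methylbut-2-en-1-yl)phenyl](3-hydroxyphenyl)methanone
Product: 9 [5,7-dihydroxy-2,2-dimethyl-8-(3-methylbut-2-en-1-yl)-2H-chromen-6-yl](3-hydroxyphenyl)methanone (target), via ortho-quinone methide 8 (not isolated)
Conditions: DDQ (1.0 equiv, slow addition), dry toluene, 60 °C, 1 h; filter, chromatography
Reagents that add atoms: none
Why: DDQ abstracts a benzylic hydride from either of the two equivalent prenyl groups (dehydrogenative cyclisation, the chemical counterpart of the flavin oxidocyclase), loss of the proton of the most acidic, non-chelated 4-OH gives 8, and its oxa-6π electrocyclisation closes ring C on that oxygen while 2-OH and 6-OH stay hydrogen-bonded to the ketone; the remaining prenyl then has only a chelated OH neighbour and reacts more slowly, and no stereocentre is formed.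

## Compound list
1 | 4-hydroxy-6-methyl-2H-pyran-2-one (triacetic acid lactone) | CC1=CC(O)=CC(=O)O1 | starting material
2 | methyl 3-hydroxybenzoate | COC(=O)c1cccc(O)c1 | starting material
3 | 4-hydroxy-6-[2-(3-hydroxyphenyl)-2-oxoethyl]-2H-pyran-2-one | O=C(CC1=CC(O)=CC(=O)O1)c1cccc(O)c1 | intermediate
4 | methyl 7-(3-hydroxyphenyl)-3,5,7-trioxoheptanoate | COC(=O)CC(=O)CC(=O)CC(=O)c1cccc(O)c1 | intermediate
5 | (3-hydroxyphenyl)(2,4,6-trihydroxyphenyl)methanone (2,3',4,6-tetrahydroxybenzophenone) | O=C(c1cccc(O)c1)c1c(O)cc(O)cc1O | intermediate
6 | prenyl bromide (1-bromo-3-methylbut-2-ene) | CC(C)=CCBr | starting material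
7 | [2,4,6-trihydroxy-3,5-bis(3-methylbut-2-en-1-yl)phenyl](3-hydroxyphenyl)methanone | CC(C)=CCc1c(O)c(CC=C(C)C)c(O)c(C(=O)c2cccc(O)c2)c1O | intermediate
8 | 3,5-dihydroxy-4-(3-hydroxybenzoyl)-2-(3-methylbut-2-en-1-yl)-6-[(Z)-3-methylbut-2-en-1-ylidene]cyclohexa-2,4-dien-1-one | CC(C)=C/C=C1\C(=O)C(CC=C(C)C)=C(O)C(C(=O)c2cccc(O)c2)=C1O | intermediate
9 | [5,7-dihydroxy-2,2-dimethyl-8-(3-methylbut-2-en-1-yl)-2H-chromen-6-yl](3-hydroxyphenyl)methanone | CC(C)=CCc1c(O)c(C(=O)c2cccc(O)c2)c(O)c2c1OC(C)(C)C=C2 | target

## Step count and risks
Total step count: 3. Longest linear sequence: 3 (1 → 5 → 7 → 9).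

All three steps carry risk. Step 1 is the least certain, then step 3, then step 2.

**Step 1.** The lithium phenoxide of 2 may acylate the poorly soluble dianion sluggishly. The anionic pyrone may open incompletely. The chain may also close by aldol attack of C2 on the aryl ketone instead of by Claisen attack on the ester.

The fallback sets out from 2 and comes back at 4. Commercial dehydroacetic acid is cleaved with Mg(OMe)2 in refluxing MeOH to methyl 3,5-dioxohexanoate F1. The soluble trilithium salt of F1 (LiN(iPr)2, THF, 0 °C) is acylated at its terminal carbon by 2. This gives the open-chain ester 4, which is now isolated after a cold acidic quench. No pyrone has to be opened. The chain is closed separately as its polyanion in 2 M aqueous KOH at rt, where only the ester remains electrophilic, to give 5.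

**Step 2.** Expected losses are mono- and tri-prenylated (dearomatised) products and O-prenylation of the ring B phenol.

The fallback sets out from 5 and comes back at 9, reversing the order of events. Compound 5 is condensed with 3-methylbut-2-enal (ethylenediammonium diacetate cat., toluene, reflux). This is a Knoevenagel-type addition followed by dehydration to an ortho-quinone methide and oxa-6π closure. It gives (5,7-dihydroxy-2,2-dimethyl-2H-chromen-6-yl)(3-hydroxyphenyl)methanone F2, and the 8-aroyl isomer is removed by chromatography. One C-prenylation with 6 (KOH, 1 equiv, H2O, 0 °C) at C8, the single free carbon of ring A, then gives 9. Only one alkylation is needed, so statistical mixtures are avoided.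

**Step 3.** Ring closure may partly use a chelated OH and give the 8-aroyl-6-prenyl isomer. A second cyclisation may give the bis-chromene. DDQ may also degrade the electron-rich ring A.

The fallback sets out from 7 and comes back at 9. It replaces hydride abstraction by electrophilic cycloetherification and elimination. PhSeCl (1.0 equiv, CH2Cl2, −78 °C) forms a seleniranium ion on one prenyl group. The free 4-OH opens it 6-endo at the tertiary carbon to give racemic [5,7-dihydroxy-2,2-dimethyl-8-(3-methylbut-2-en-1-yl)-3-(phenylselanyl)-3,4-dihydro-2H-chromen-6-yl](3-hydroxyphenyl)methanone F3. Oxidation with H2O2 (THF, 0 °C → rt) triggers selenoxide syn-elimination. Because C2 is quaternary, the elimination can only take a C4 hydrogen. This installs the C3=C4 double bond of 9 and erases the temporary stereocentre.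

## Further compounds
F1 | step 1 | methyl 3,5-dioxohexanoate | COC(=O)CC(=O)CC(C)=O
F2 | step 2 | (5,7-dihydroxy-2,2-dimethyl-2H-chromen-6-yl)(3-hydroxyphenyl)methanone | CC1(C)C=Cc2c(O1)cc(O)c(C(=O)c1cccc(O)c1)c2O
F3 | step 3 | [5,7-dihydroxy-2,2-dimethyl-8-(3-methylbut-2-en-1-yl)-3-(phenylselanyl)-3,4-dihydro-2H-chromen-6-yl](3-hydroxyphenyl)methanone (racemic) | CC(C)=CCc1c(O)c(C(=O)c2cccc(O)c2)c(O)c2c1OC(C)(C)C([Se]c1ccccc1)C2
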